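**Retrosynthetic overview**
- The oxolane is the only ring and is formed last: 5-exo bromoetherification of an open-chain (E)-allylic chloride makes the C6–O and C7–Br bonds in one anti addition.
- Before that, C8–Cl comes from an allylic alcohol and the (E)-bromoalkene (C1=C2) from Takai olefination of a C2 aldehyde.
- The C3–OH/C4–Br anti-bromohydrin comes from bromide opening of a (2S,3S)-2,3-epoxy alcohol, reached by matched Sharpless epoxidation and Payne rearrangement of an (S)-secondary allylic alcohol.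
- Key C4–C5 bond: Brown asymmetric allylboration of methacrolein; the (E)-C6=C7 unit is then added by cross-metathesis with methyl methacrylate.

Assumption: locants C1–C8 in the comments follow the open chain BrC1H=C2H–C3(CH3)(O)–C4H(Br)–C5H2–C6H(O)–C7(CH3)(Br)–C8H2Cl; (−)-Ipc2BOMe, CrBr2 and the metathesis catalyst are bought.

**Step 1**
Reactants: 1 methacrolein; 2 (−)-B-methoxydiisopinocampheylborane; 3 allylmagnesium bromide
Product: 6 (3S)-2-methylhexa-1,5-dien-3-ol, via (−)-B-allyldiisopinocampheylborane 4 (not isolated), via diisopinocampheylborinate ester 5 (not isolated)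
Conditions: 2, 3, Et2O, −78 °C → rt; then 1, Et2O, −78 °C; then 3 M NaOH, 30% H2O2, rt
Reagents that add atoms: none
Why: Brown asymmetric allylboration (carbonyl allylation) joins the two fragments through a chair-like six-membered transition state in which the isopinocampheyl groups from (+)-α-pinene steer the allyl group to the Si face of the aldehyde, setting the C4 carbinol as S (about 90% ee).

**Step 2**
Reactants: 6 (3S)-2-methylhexa-1,5-dien-3-ol; 7 methyl methacrylate
Product: 8 methyl (2E,5S)-5-hydroxy-2,6-dimethylhepta-2,6-dienoate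
Conditions: 7 (10 equiv), second-generation Hoveyda–Grubbs catalyst (5 mol %), CH2Cl2, 40 °C
Reagents that add atoms: none
Why: Olefin cross-metathesis engages only the monosubstituted alkene (the isopropenyl group next to the carbinol is too hindered) and gives the trisubstituted enoate as the thermodynamically favoured E isomer, which fixes the C6=C7 geometry that later relates C6 and C7.

**Step 3**
Reactants: 8 methyl (2E,5S)-5-hydroxy-2,6-dimethylhepta-2,6-dienoate
Product: 9 (2E,5S)-2,6-dimethylhepta-2,6-diene-1,5-diol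
Conditions: i-Bu2AlH (3.5 equiv), CH2Cl2, −78 → −20 °C; aq. potassium sodium tartrate
Reagents that add atoms: none
Why: 1,2-Reduction of the conjugated ester with i-Bu2AlH at low temperature gives the allylic alcohol without touching the alkenes or the stereocentre.

**Step 4**
Reactants: 9 (2E,5S)-2,6-dimethylhepta-2,6-diene-1,5-diol
Product: 10 (3S,5E)-7-[(tert-butyldiphenylsilyl)oxy]-2,6-dimethylhepta-1,5-dien-3-ol
Conditions: TBDPSCl (1.05 equiv), imidazole, CH2Cl2, 0 °C
Reagents that add atoms: tert-butyl(chloro)diphenylsilane, CC(C)(C)[Si](Cl)(c1ccccc1)c1ccccc1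
Why: Silylation with the bulky chlorosilane is selective for the unhindered primary allylic hydroxyl over the secondary one flanked by the isopropenyl group.

**Step 5**
Reactants: 10 (3S,5E)-7-[(tert-butyldiphenylsilyl)oxy]-2,6-dimethylhepta-1,5-dien-3-ol
Product: 11 (1S,3E)-5-[(tert-butyldiphenylsilyl)oxy]-4-methyl-1-[(2R)-2-methyloxiran-2-yl]pent-3-en-1-ol
Conditions: Ti(OiPr)4 (10 mol %), L-(+)-DIPT (15 mol %), t-BuOOH (1.5 equiv), 4 Å MS, CH2Cl2, −20 °C
Reagents that add atoms: tert-butyl hydroperoxide, CC(C)(C)OO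
Why: Sharpless asymmetric epoxidation in the matched (fast-reacting) pairing of the S carbinol with L-(+)-tartrate delivers oxygen to one face of the isopropenyl alkene to give the erythro epoxy alcohol (new quaternary centre R), leaves the homoallylic trisubstituted alkene alone and, acting as a kinetic resolution, raises the enantiomeric purity.

**Step 6**
Reactants: 11 (1S,3E)-5-[(tert-butyldiphenylsilyl)oxy]-4-methyl-1-[(2R)-2-methyloxiran-2-yl]pent-3-en-1-ol
Product: 12 {(2S,3S)-3-[(2E)-4-[(tert-butyldiphenylsilyl)oxy]-3-methylbut-2-en-1-yl]-2-methyloxiran-2-yl}methanol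
Conditions: 0.5 M aq. NaOH, t-BuOH, 0 °C → rt
Reagents that add atoms: none
Why: Payne rearrangement: the C4 alkoxide opens the neighbouring epoxide at the quaternary carbon by intramolecular SN2 with inversion, and the equilibrium lies on the side of the trisubstituted epoxide with a primary alkoxide, giving the (2S,3S)-2,3-epoxy alcohol.

**Step 7**
Reactants: 12 {(2S,3S)-3-[(2E)-4-[(tert-butyldiphenylsilyl)oxy]-3-methylbut-2-en-1-yl]-2-methyloxiran-2-yl}methanol
Product: 13 (2S,3R,5E)-3-bromo-7-[(tert-butyldiphenylsilyl)oxy]-2,6-dimethylhept-5-ene-1,2-diol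
Conditions: Et2NH2Br (2 equiv), Ti(OiPr)4 (1.5 equiv), CH2Cl2, rt
Reagents that add atoms: diethylammonium bromide, CC[NH2+]CC.[Br-]
Why: Titanium-chelate-directed C-3-selective opening of a 2,3-epoxy alcohol by bromide is an SN2 reaction with inversion at the secondary carbon, so the (2S,3S) epoxide gives the anti bromohydrin with C4 as R (bromide) and C3 as S (tertiary alcohol).

**Step 8**
Reactants: 13 (2S,3R,5E)-3-bromo-7-[(tert-butyldiphenylsilyl)oxy]-2,6-dimethylhept-5-ene-1,2-diol
Product: 14 (2S,3R,5E)-3-bromo-7-[(tert-butyldiphenylsilyl)oxy]-2,6-dimethyl-1,2-bis[(triethylsilyl)oxy]hept-5-ene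
Conditions: Et3SiOTf (2.5 equiv), 2,6-lutidine, CH2Cl2, −78 → 0 °C
Reagents that add atoms: triethylsilyl trifluoromethanesulfonate, CC[Si](CC)(CC)OS(=O)(=O)C(F)(F)F
Why: The silyl triflate silylates both the primary and the hindered tertiary hydroxyl, which masks the bromohydrin against base-induced epoxide closure in the following steps.

**Step 9**
Reactants: 14 (2S,3R,5E)-3-bromo-7-[(tert-butyldiphenylsilyl)oxy]-2,6-dimethyl-1,2-bis[(triethylsilyl)oxy]hept-5-ene
Product: 15 (2S,3R,5E)-3-bromo-7-[(tert-butyldiphenylsilyl)oxy]-2,6-dimethyl-2-[(triethylsilyl)oxy]hept-5-enal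
Conditions: (COCl)2, DMSO, CH2Cl2, −78 → −40 °C; then Et3N, −78 → 0 °C
Reagents that add atoms: none
Why: Under Swern conditions the primary triethylsilyl ether is cleaved and oxidised selectively (the tertiary silyl ether and the bulky primary silyl ether survive), and the aldehyde can neither epimerise nor eliminate because its α-carbon is quaternary.

**Step 10**
Reactants: 15 (2S,3R,5E)-3-bromo-7-[(tert-butyldiphenylsilyl)oxy]-2,6-dimethyl-2-[(triethylsilyl)oxy]hept-5-enal; 16 bromoform
Product: 17 (1E,3S,4R,6E)-1,4-dibromo-8-[(tert-butyldiphenylsilyl)oxy]-3,7-dimethyl-3-[(triethylsilyl)oxy]octa-1,6-diene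
Conditions: CrBr2 (8 equiv), 16 (3 equiv), THF, rt → 50 °C
Reagents that add atoms: none
Why: Takai olefination: the geminal dichromium species formed from bromoform adds to the aldehyde and anti-elimination gives the E-bromoalkene, CrBr2 being used so that no chloroalkene arises by halide exchange.

**Step 11**
Reactants: 17 (1E,3S,4R,6E)-1,4-dibromo-8-[(tert-butyldiphenylsilyl)oxy]-3,7-dimethyl-3-[(triethylsilyl)oxy]octa-1,6-diene
Product: 18 (2E,5R,6S,7E)-5,8-dibromo-2,6-dimethylocta-2,7-diene-1,6-diol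
Conditions: HF·pyridine, pyridine, THF, 0 °C → rt
Reagents that add atoms: none
Why: Acidic fluoride cleaves both silyl ethers (Si–F bond formation) without the basic conditions that would close the bromohydrin to an epoxide.

**Step 12**
Reactants: 18 (2E,5R,6S,7E)-5,8-dibromo-2,6-dimethylocta-2,7-diene-1,6-diol
Product: 20 (1E,3S,4R,6E)-1,4-dibromo-8-chloro-3,7-dimethylocta-1,6-dien-3-ol, via allylic methanesulfonate 19 (not isolated)
Conditions: MsCl, 2,4,6-collidine, LiCl, DMF, 0 °C
Reagents that add atoms: methanesulfonyl chloride, CS(=O)(=O)Cl (atoms kept in 19 only); lithium chloride, [Li+].[Cl-]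
Why: Meyers-type allylic chlorination: only the primary allylic hydroxyl is mesylated and chloride displaces the mesylate by SN2 without allylic transposition, so the E geometry is kept and the tertiary alcohol is untouched.

**Step 13**
Reactants: 20 (1E,3S,4R,6E)-1,4-dibromo-8-chloro-3,7-dimethylocta-1,6-dien-3-ol
Product: 21 (2S,3R,5R)-3-bromo-2-[(E)-2-bromoethenyl]-5-[(2R)-2-bromo-1-chloropropan-2-yl]-2-methyloxolane
Conditions: NBS (1.1 equiv), CH2Cl2, 0 °C, dark
Reagents that add atoms: N-bromosuccinimide, O=C1CCC(=O)N1Br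
Why: 5-exo bromoetherification: NBS forms the bromonium ion on the electron-richer trisubstituted alkene and the tertiary hydroxyl opens it at C6 anti to bromine, so the E geometry can only give the 6R,7R or 6S,7S pair, and a chair-like transition state with the C4 bromine and the reacting alkene pseudo-equatorial (3,5-cis) is expected to favour the 6R,7R target, the other diastereomer being removed by chromatography.

**Compound list**
1 | methacrolein (2-methylprop-2-enal) | CC(=C)C=O | starting material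
2 | (−)-B-methoxydiisopinocampheylborane [(−)-Ipc2BOMe, from (+)-α-pinene] | COB([C@@H]1C[C@@H]2C[C@H]([C@H]1C)C2(C)C)[C@@H]1C[C@@H]2C[C@H]([C@H]1C)C2(C)C | starting material
3 | allylmagnesium bromide | C=CC[Mg]Br | starting material
4 | (−)-B-allyldiisopinocampheylborane | C=CCB([C@@H]1C[C@@H]2C[C@H]([C@H]1C)C2(C)C)[C@@H]1C[C@@H]2C[C@H]([C@H]1C)C2(C)C | intermediate
5 | (3S)-2-methylhexa-1,5-dien-3-yl diisopinocampheylborinate | C=C(C)[C@@H](OB([C@@H]1C[C@@H]2C[C@H]([C@H]1C)C2(C)C)[C@@H]1C[C@@H]2C[C@H]([C@H]1C)C2(C)C)CC=C | intermediate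
6 | (3S)-2-methylhexa-1,5-dien-3-ol | C=C(C)[C@@H](O)CC=C | intermediate
7 | methyl methacrylate | C=C(C)C(=O)OC | starting material
8 | methyl (2E,5S)-5-hydroxy-2,6-dimethylhepta-2,6-dienoate | C=C(C)[C@@H](O)C/C=C(\C)C(=O)OC | intermediate
9 | (2E,5S)-2,6-dimethylhepta-2,6-diene-1,5-diol | C=C(C)[C@@H](O)C/C=C(\C)CO | intermediate
10 | (3S,5E)-7-[(tert-butyldiphenylsilyl)oxy]-2,6-dimethylhepta-1,5-dien-3-ol | C=C(C)[C@@H](O)C/C=C(\C)CO[Si](c1ccccc1)(c1ccccc1)C(C)(C)C | intermediate
11 | (1S,3E)-5-[(tert-butyldiphenylsilyl)oxy]-4-methyl-1-[(2R)-2-methyloxiran-2-yl]pent-3-en-1-ol | C[C@@]1(CO1)[C@@H](O)C/C=C(\C)CO[Si](c1ccccc1)(c1ccccc1)C(C)(C)C | intermediate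
12 | {(2S,3S)-3-[(2E)-4-[(tert-butyldiphenylsilyl)oxy]-3-methylbut-2-en-1-yl]-2-methyloxiran-2-yl}methanol | OC[C@]1(C)O[C@H]1C/C=C(\C)CO[Si](c1ccccc1)(c1ccccc1)C(C)(C)C | intermediate
13 | (2S,3R,5E)-3-bromo-7-[(tert-butyldiphenylsilyl)oxy]-2,6-dimethylhept-5-ene-1,2-diol | OC[C@](C)(O)[C@H](Br)C/C=C(\C)CO[Si](c1ccccc1)(c1ccccc1)C(C)(C)C | intermediate
14 | (2S,3R,5E)-3-bromo-7-[(tert-butyldiphenylsilyl)oxy]-2,6-dimethyl-1,2-bis[(triethylsilyl)oxy]hept-5-ene | CC[Si](CC)(CC)OC[C@](C)(O[Si](CC)(CC)CC)[C@H](Br)C/C=C(\C)CO[Si](c1ccccc1)(c1ccccc1)C(C)(C)C | intermediate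
15 | (2S,3R,5E)-3-bromo-7-[(tert-butyldiphenylsilyl)oxy]-2,6-dimethyl-2-[(triethylsilyl)oxy]hept-5-enal | O=C[C@](C)(O[Si](CC)(CC)CC)[C@H](Br)C/C=C(\C)CO[Si](c1ccccc1)(c1ccccc1)C(C)(C)C | intermediate
16 | bromoform | BrC(Br)Br | starting material
17 | (1E,3S,4R,6E)-1,4-dibromo-8-[(tert-butyldiphenylsilyl)oxy]-3,7-dimethyl-3-[(triethylsilyl)oxy]octa-1,6-diene | Br/C=C/[C@](C)(O[Si](CC)(CC)CC)[C@H](Br)C/C=C(\C)CO[Si](c1ccccc1)(c1ccccc1)C(C)(C)C | intermediate
18 | (2E,5R,6S,7E)-5,8-dibromo-2,6-dimethylocta-2,7-diene-1,6-diol | Br/C=C/[C@](C)(O)[C@H](Br)C/C=C(\C)CO | intermediate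
19 | (2E,5R,6S,7E)-5,8-dibromo-6-hydroxy-2,6-dimethylocta-2,7-dien-1-yl methanesulfonate | Br/C=C/[C@](C)(O)[C@H](Br)C/C=C(\C)COS(C)(=O)=O | intermediate
20 | (1E,3S,4R,6E)-1,4-dibromo-8-chloro-3,7-dimethylocta-1,6-dien-3-ol | Br/C=C/[C@](C)(O)[C@H](Br)C/C=C(\C)CCl | intermediate
21 | (2S,3R,5R)-3-bromo-2-[(E)-2-bromoethenyl]-5-[(2R)-2-bromo-1-chloropropan-2-yl]-2-methyloxolane | C[C@](Br)(CCl)[C@H]1C[C@@H](Br)[C@](C)(/C=C/Br)O1 | target

**Step count**
Total steps: 13. Longest linear sequence: 13 steps (1 → 21).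

**Steps most likely to fail, with fallbacks**

Step 13 (bromoetherification). The face selectivity rests on substrate control only and may be modest, and some 6-endo oxane may form. The fallback sets out from 20 and comes back at 21; it lets a reagent choose the face. Compound 20 is silylated (Et3SiOTf, 2,6-lutidine, CH2Cl2) to triethyl{[(1E,3S,4R,6E)-1,4-dibromo-8-chloro-3,7-dimethylocta-1,6-dien-3-yl]oxy}silane F5. Shi epoxidation with the D-fructose-derived ketone (KHSO5, K2CO3 buffer, MeCN/dimethoxymethane, 0 °C) then gives the 6R,7S epoxide {[(1E,3S,4R)-1,4-dibromo-5-[(2R,3S)-3-(chloromethyl)-3-methyloxiran-2-yl]-3-methylpent-1-en-3-yl]oxy}triethylsilane F6. Li2NiBr4 in THF opens the epoxide at the secondary carbon with inversion to the bromohydrin (2R,3S,5R,6S,7E)-3,5,8-tribromo-1-chloro-2,6-dimethyl-6-[(triethylsilyl)oxy]oct-7-en-2-ol F7. BF3·OEt2 in CH2Cl2 at −40 °C ionises the tertiary alcohol with participation of the neighbouring bromine, which re-forms the bromonium ion on one defined face; the C3 oxygen closes the ring at C6 with loss of the silyl group and gives 21.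

Step 7 (bromide opening). Bromide may attack the quaternary epoxide carbon instead of C4. The fallback sets out from 12 and comes back at 13. Compound 12 is oxidised (TEMPO, PhI(OAc)2, MeCN–H2O) to (2R,3S)-3-[(2E)-4-[(tert-butyldiphenylsilyl)oxy]-3-methylbut-2-en-1-yl]-2-methyloxirane-2-carboxylic acid F2, which Me3SiCHN2 converts into methyl (2R,3S)-3-[(2E)-4-[(tert-butyldiphenylsilyl)oxy]-3-methylbut-2-en-1-yl]-2-methyloxirane-2-carboxylate F3. In this glycidic ester the carbonyl group suppresses ionisation at the quaternary carbon, so MgBr2·OEt2 (Et2O, 0 °C) can only deliver bromide to the β-carbon with inversion, giving methyl (2S,3R,5E)-3-bromo-7-[(tert-butyldiphenylsilyl)oxy]-2-hydroxy-2,6-dimethylhept-5-enoate F4. Reduction with i-Bu2AlH (CH2Cl2, −78 → 0 °C) returns 13.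

Step 6 (Payne rearrangement). The equilibrium may not lie far enough on the side of 12, and hydroxide may open the terminal epoxide of 11. The fallback sets out from 10 and comes back at 12, bypassing 11. A 1,3-transposition of the allylic hydroxyl of 10 with Ph3SiOReO3 (2 mol %, Et2O, 0 °C) gives the primary allylic alcohol (2E,5E)-7-[(tert-butyldiphenylsilyl)oxy]-2,6-dimethylhepta-2,5-dien-1-ol F1. Sharpless epoxidation of F1 (Ti(OiPr)4, L-(+)-DIPT, t-BuOOH, 4 Å MS, CH2Cl2, −20 °C) gives 12 directly, with both epoxide centres set by the tartrate alone; the C4 stereocentre from step 1 is given up on this path.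

**Further compounds**
F1 | step 6 | (2E,5E)-7-[(tert-butyldiphenylsilyl)oxy]-2,6-dimethylhepta-2,5-dien-1-ol | OC/C(C)=C/C/C=C(\C)CO[Si](c1ccccc1)(c1ccccc1)C(C)(C)C
F2 | step 7 | (2R,3S)-3-[(2E)-4-[(tert-butyldiphenylsilyl)oxy]-3-methylbut-2-en-1-yl]-2-methyloxirane-2-carboxylic acid | OC(=O)[C@]1(C)O[C@H]1C/C=C(\C)CO[Si](c1ccccc1)(c1ccccc1)C(C)(C)C
F3 | step 7 | methyl (2R,3S)-3-[(2E)-4-[(tert-butyldiphenylsilyl)oxy]-3-methylbut-2-en-1-yl]-2-methyloxirane-2-carboxylate | COC(=O)[C@]1(C)O[C@H]1C/C=C(\C)CO[Si](c1ccccc1)(c1ccccc1)C(C)(C)C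
F4 | step 7 | methyl (2S,3R,5E)-3-bromo-7-[(tert-butyldiphenylsilyl)oxy]-2-hydroxy-2,6-dimethylhept-5-enoate | COC(=O)[C@](C)(O)[C@H](Br)C/C=C(\C)CO[Si](c1ccccc1)(c1ccccc1)C(C)(C)C
F5 | step 13 | triethyl{[(1E,3S,4R,6E)-1,4-dibromo-8-chloro-3,7-dimethylocta-1,6-dien-3-yl]oxy}silane | Br/C=C/[C@](C)(O[Si](CC)(CC)CC)[C@H](Br)C/C=C(\C)CCl
F6 | step 13 | {[(1E,3S,4R)-1,4-dibromo-5-[(2R,3S)-3-(chloromethyl)-3-methyloxiran-2-yl]-3-methylpent-1-en-3-yl]oxy}triethylsilane | Br/C=C/[C@](C)(O[Si](CC)(CC)CC)[C@H](Br)C[C@H]1O[C@]1(C)CCl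
F7 | step 13 | (2R,3S,5R,6S,7E)-3,5,8-tribromo-1-chloro-2,6-dimethyl-6-[(triethylsilyl)oxy]oct-7-en-2-ol | Br/C=C/[C@](C)(O[Si](CC)(CC)CC)[C@H](Br)C[C@H](Br)[C@](C)(O)CCl
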